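**Retrosynthetic overview**
- The only ring is the pyrrole. Both ring C–N bonds (N1–C2 and N1–C5) are disconnected together, as a [4+1] aza-annulation of a perbrominated C4 dielectrophile with a traceless NH donor.
- The C4 partner is 1,1,2,3,4,4-hexabromobuta-1,3-diene and the NH donor is methyl carbamate. All four C–Br bonds of the target are already on the acyclic diene, and one bromide leaves from each CBr2 terminus.
- The hexabromodiene comes from 1,4-dibromobuta-1,3-diyne plus 2 Br2, and the dibromodiyne from commercial 1,4-bis(trimethylsilyl)buta-1,3-diyne by Si-to-Br exchange.
- Ring order: one ring, formed last (step 2), with the carbamate cleaved in the same flask.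

Assumption: the target is achiral (planar aromatic, no stereocentre), so "single enantiomer" adds no requirement and no stereocentre has to be set or protected.

**Route**

Step 1
Reactants: 1 1,4-bis(trimethylsilyl)buta-1,3-diyne
Product: 3 1,1,2,3,4,4-hexabromobuta-1,3-diene, via 1,4-dibromobuta-1,3-diyne 2 (not isolated)
Conditions: NBS (2.2 equiv), AgNO3 (10 mol %), acetone, 0 °C to rt, dark; pentane/H2O partition, solution kept dilute and cold, never concentrated; then Br2 (2.1 equiv), CH2Cl2, 0 °C to rt, dark
Reagents that add atoms: N-bromosuccinimide O=C1CCC(=O)N1Br; bromine BrBr
Why: Silver-catalysed desilylative bromination of the alkynylsilane (via the silver acetylide) gives the dibromodiyne, and electrophilic addition of one Br2 to each bromoalkyne then stops at the hexabromodiene because the perbrominated alkenes are deactivated and hindered; no stereo-element is created.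

Step 2
Reactants: 3 1,1,2,3,4,4-hexabromobuta-1,3-diene; 4 methyl carbamate
Product: 8 2,3,4,5-tetrabromo-1H-pyrrole, via bromodienyl carbamate 5 (not isolated), via N-methoxycarbonyl tetrabromopyrrole 6 (not isolated), via caesium tetrabromopyrrolide 7 (not isolated)
Conditions: 4 (1.05 equiv), CuI (10 mol %), 3,4,7,8-tetramethyl-1,10-phenanthroline (20 mol %), Cs2CO3 (3.5 equiv), THF, 60 °C, dark; then MeOH, 0 °C; then AcOH, 0 °C
Reagents that add atoms: none
Why: Proposed new method: a copper-catalysed [4+1] aza-annulation of a perbromodiene with a carbamate as traceless NH donor. The Cu(I) amidate substitutes one bromide of a gem-dibromovinyl terminus (the most activated and least hindered C–Br bonds of 3) to give 5. The amidate of 5 equilibrates its C1=C2 geometry through its aza-enolate form and closes on C4, either by a second Cu(I)/Cu(III) C–N coupling or by 6π electrocyclisation of the 1-azapentadienyl anion followed by β-bromide loss, with aromatisation as the driving force, giving 6. The activated N-acyl group of 6 is then passed to methoxide, so the product sits as the deactivated pyrrolide 7 until acetic acid releases 8. The closest known reaction type is the Cu-catalysed double N-alkenylation of carbamates with 1,4-dihalo-1,3-dienes (Goldberg-type pyrrole synthesis), together with Cu/Pd cyclisations of gem-dibromoolefins that keep one bromine (2-bromoindoles, 2-bromobenzofurans). No stereocentre is formed.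

**Compound list**
1 | 1,4-bis(trimethylsilyl)buta-1,3-diyne | C[Si](C)(C)C#CC#C[Si](C)(C)C | starting material
2 | 1,4-dibromobuta-1,3-diyne | BrC#CC#CBr | intermediate
3 | 1,1,2,3,4,4-hexabromobuta-1,3-diene | BrC(Br)=C(Br)C(Br)=C(Br)Br | intermediate
4 | methyl carbamate | COC(N)=O | starting material
5 | methyl N-[(1Z)-1,2,3,4,4-pentabromobuta-1,3-dien-1-yl]carbamate (bromodienyl carbamate; the 1Z isomer shown is the one that closes, E and Z interconvert in the flask) | COC(=O)N/C(Br)=C(Br)\C(Br)=C(Br)Br | intermediate
6 | methyl 2,3,4,5-tetrabromo-1H-pyrrole-1-carboxylate (N-methoxycarbonyl tetrabromopyrrole) | COC(=O)n1c(Br)c(Br)c(Br)c1Br | intermediate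
7 | caesium 2,3,4,5-tetrabromopyrrol-1-ide (caesium tetrabromopyrrolide) | [Cs+].Brc1[n-]c(Br)c(Br)c1Br | intermediate
8 | 2,3,4,5-tetrabromo-1H-pyrrole (tetrabromopyrrole) | Brc1[nH]c(Br)c(Br)c1Br | target

**Step count and risks**
Total step count: 2. Longest linear sequence: 2 steps (1 to 3 to 8); 4 enters in step 2. The route has only two steps, so both are ranked and there is no third.

Most likely to fail: step 2 (the proposed new annulation).
- Failure modes: halophilic attack or reductive debromination of 3 to bromoalkynes; loss of HBr from 5 to an N-acyl ketenimine; a second amidation at the same terminus or at C2/C3; slow closure because 3 is skewed about C2–C3.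
- Product handling: 8 is light- and heat-sensitive, so it should be worked up cold and in the dark, purified quickly and stored at −20 °C under argon.
- Fallback (known chemistry): it sets out from 4 and returns to the route at 8. Compound 4 is condensed with 2,5-dimethoxytetrahydrofuran in acetic acid at 110 °C (Clauson–Kaas reaction, which still builds the ring through its two C–N bonds) to give methyl 1H-pyrrole-1-carboxylate F1. Methanolysis with NaOMe in MeOH at rt removes the carbamate and gives 1H-pyrrole F2, which can also simply be bought. Exhaustive electrophilic bromination of F2 with NBS (4.0 equiv) in THF at −78 to −10 °C in the dark then delivers 8.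

Second: step 1.
- Failure modes: compound 2 is shock-sensitive when neat and must stay in cold dilute solution; over-addition of Br2 or incomplete Si-to-Br exchange would lower the yield of 3.
- Fallback: it sets out from 1 and returns to the route at 3, reversing the order of events so that no haloalkyne is ever formed. Br2 (2.05 equiv) in CH2Cl2 at −20 °C to rt in the dark adds anti across each triple bond of 1 to give (1E,3E)-1,2,3,4-tetrabromo-1,4-bis(trimethylsilyl)buta-1,3-diene F3. Electrophilic ipso-bromodesilylation of both vinylsilane termini (excess Br2, catalytic AlBr3, CH2Cl2, 40 °C, volatiles removed under vacuum) then gives 3, which goes into step 2 as before.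

**Further compounds**
F1 | step 2 | methyl 1H-pyrrole-1-carboxylate | COC(=O)n1cccc1
F2 | step 2 | 1H-pyrrole | c1cc[nH]c1
F3 | step 1 | (1E,3E)-1,2,3,4-tetrabromo-1,4-bis(trimethylsilyl)buta-1,3-diene | C[Si](C)(C)C(/Br)=C(\Br)C(/Br)=C(\Br)[Si](C)(C)C
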